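The route rests on cutting the C3–C1' bond that ties ring C of the chromone to ring B. C1' of ring B has oxygen at C2' (ortho) and at C4' (para, the pyran oxygen), so ring B migrates readily to an electron-poor carbon. Oxidation of a 2'-hydroxychalcone with Tl(NO3)3 in methanol therefore moves ring B from the β- to the α-carbon, forging C3–C1' and leaving the future C2 as a dimethyl acetal in one operation. The precursor is the (E)-chalcone of 4-O-MOM-2,4-dihydroxyacetophenone and a 5-O-MOM chroman-6-carbaldehyde. The pyran stays saturated through the oxidation and is dehydrogenated with DDQ at the end.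

Key step: step 7

Remark: the target is achiral; the sp3 centres created on the way are racemic and are destroyed later, and the only geometric element, the E alkene of 11, is set thermodynamically.

Step 1
Reactants: 1 4-methoxyresorcinol
Product: 3 2,4-dihydroxy-5-methoxybenzaldehyde, via aryl iminium chloride 2 (not isolated)
Conditions: POCl3, DMF, MeCN, 0 °C → rt; then H2O, 50 °C
Reagents that add atoms: N,N-dimethylformamide CN(C)C=O; water O
Why: Vilsmeier–Haack formylation, in which the chloroiminium ion attacks the ring carbon that is ortho to one hydroxyl and para to the other (the carbon between the two hydroxyls is more hindered and the remaining one is not activated), and water hydrolyses iminium salt 2 to the aldehyde.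

Step 2
Reactants: 3 2,4-dihydroxy-5-methoxybenzaldehyde; 4 3-methylbut-2-enal
Product: 6 5-hydroxy-8-methoxy-2,2-dimethyl-2H-chromene-6-carbaldehyde, via ortho-quinone methide 5 (not isolated)
Conditions: Ca(OH)2, MeOH, rt
Reagents that add atoms: none
Why: Base-mediated chromenylation of a resorcinol with an enal (aldol-type C-alkylation, dehydration, oxa-6π electrocyclisation): the calcium phenoxide can attack only through C3, since C5 carries the methoxy group, and the quinone methide should form through the 4-oxygen because the 2-hydroxyl stays hydrogen-bonded to the formyl group.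

Step 3
Reactants: 6 5-hydroxy-8-methoxy-2,2-dimethyl-2H-chromene-6-carbaldehyde
Product: 7 5-hydroxy-8-methoxy-2,2-dimethylchroman-6-carbaldehyde
Conditions: H2 (1 atm), 10% Pd/C, EtOAc, rt
Reagents that add atoms: none
Why: Catalytic hydrogenation, in which the cis-disubstituted styrene-type alkene should be reduced well before the chelated, electron-rich aryl aldehyde if the uptake is stopped at one equivalent.

Step 4
Reactants: 7 5-hydroxy-8-methoxy-2,2-dimethylchroman-6-carbaldehyde
Product: 8 8-methoxy-5-(methoxymethoxy)-2,2-dimethylchroman-6-carbaldehyde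
Conditions: NaH, MOMCl, DMF, 0 °C → rt
Reagents that add atoms: chloromethyl methyl ether COCCl
Why: Williamson-type O-alkylation, with NaH needed to break the hydrogen bond of the hindered phenol to the formyl group, giving an acetal ether that withstands the hydroxide of step 6.

Step 5
Reactants: 9 2,4-dihydroxyacetophenone
Product: 10 1-[2-hydroxy-4-(methoxymethoxy)phenyl]ethanone
Conditions: MOMCl, K2CO3, acetone, rt
Reagents that add atoms: chloromethyl methyl ether COCCl
Why: Selective Williamson-type O-alkylation, since the weak base ionises only the free 4-hydroxyl while the 2-hydroxyl remains chelated to the acetyl group.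

Step 6
Reactants: 8 8-methoxy-5-(methoxymethoxy)-2,2-dimethylchroman-6-carbaldehyde; 10 1-[2-hydroxy-4-(methoxymethoxy)phenyl]ethanone
Product: 11 (E)-1-[2-hydroxy-4-(methoxymethoxy)phenyl]-3-[8-methoxy-5-(methoxymethoxy)-2,2-dimethylchroman-6-yl]prop-2-en-1-one
Conditions: KOH, EtOH–H2O, rt
Reagents that add atoms: none
Why: Claisen–Schmidt condensation between a methyl ketone and an aldehyde that cannot enolise, the E1cB dehydration of the aldol giving the conjugated (E)-enone under thermodynamic control while the MOM ethers are inert to hydroxide.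

Step 7
Reactants: 11 (E)-1-[2-hydroxy-4-(methoxymethoxy)phenyl]-3-[8-methoxy-5-(methoxymethoxy)-2,2-dimethylchroman-6-yl]prop-2-en-1-one
Product: 13 1-[2-hydroxy-4-(methoxymethoxy)phenyl]-3,3-dimethoxy-2-[8-methoxy-5-(methoxymethoxy)-2,2-dimethylchroman-6-yl]propan-1-one (racemic), via oxythallation adduct 12 (not isolated)
Conditions: Tl(NO3)3·3H2O, MeOH–HC(OMe)3, rt
Reagents that add atoms: methanol CO
Why: Trivalent thallium adds across the enone in methanol so that a methoxy group sits on the benzylic β-carbon and the metal on the α-carbon (adduct 12); heterolysis of the C–Tl bond, which releases TlNO3, is assisted by ring B, whose C1' bridges through a phenonium ion and ends on the α-carbon, and methanol traps the resulting oxocarbenium ion as the dimethyl acetal. The closest known reaction type is the thallium trinitrate oxidative rearrangement of 2'-hydroxychalcones used to make isoflavones. No ring is closed here; the acetal carbon becomes C2 only in step 8. The one new sp3 centre (the α-carbon) forms as a racemate with no controlling element and is flattened to C3 in step 8. Aryl migration must beat aroyl migration and direct closure of the ring A phenol to an aurone or flavone; the oxygens ortho (OMOM) and para (pyran oxygen) to C1' make ring B by far the better migrating group, and methanol in large excess, not the phenol, is the nucleophile. The saturated chroman offers the metal no second alkene, and the orthoformate keeps the medium dry so that the MOM ethers should outlast the nitric acid released.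

Step 8
Reactants: 13 1-[2-hydroxy-4-(methoxymethoxy)phenyl]-3,3-dimethoxy-2-[8-methoxy-5-(methoxymethoxy)-2,2-dimethylchroman-6-yl]propan-1-one
Product: 14 7-hydroxy-3-(5-hydroxy-8-methoxy-2,2-dimethylchroman-6-yl)-4H-chromen-4-one
Conditions: conc. HCl, MeOH, 60 °C
Reagents that add atoms: none
Why: Acid-catalysed acetal ionisation, six-membered closure by the ring A phenol (free from the outset) and irreversible loss of methanol to the γ-pyrone, with solvolysis of both MOM ethers in the same pot; a five-membered cyclic acetal formed by the newly freed ring B phenol would be expected to stay in equilibrium with the oxocarbenium ion and drain to the isoflavone.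

Step 9
Reactants: 14 7-hydroxy-3-(5-hydroxy-8-methoxy-2,2-dimethylchroman-6-yl)-4H-chromen-4-one
Product: 15 3-(5-acetoxy-8-methoxy-2,2-dimethylchroman-6-yl)-4-oxo-4H-chromen-7-yl acetate
Conditions: Ac2O, pyridine, DMAP (cat.), rt
Reagents that add atoms: acetic anhydride CC(=O)OC(C)=O
Why: Nucleophile-catalysed O-acylation of both phenols, which masks the para-methoxyphenol of ring B so that the quinone oxidant of step 10 cannot turn it into a quinone.

Step 10
Reactants: 15 3-(5-acetoxy-8-methoxy-2,2-dimethylchroman-6-yl)-4-oxo-4H-chromen-7-yl acetate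
Product: 16 3-(5-acetoxy-8-methoxy-2,2-dimethyl-2H-chromen-6-yl)-4-oxo-4H-chromen-7-yl acetate
Conditions: DDQ, 1,4-dioxane, reflux
Reagents that add atoms: none
Why: DDQ dehydrogenation of a 2,2-dimethylchroman to the 2H-chromene by hydride abstraction from benzylic C4 (the cation is stabilised by the ring oxygen ortho to C4a) and loss of a C3 proton, the gem-dimethyl group stopping the oxidation at the alkene.

Step 11
Reactants: 16 3-(5-acetoxy-8-methoxy-2,2-dimethyl-2H-chromen-6-yl)-4-oxo-4H-chromen-7-yl acetate
Product: 17 7-hydroxy-3-(5-hydroxy-8-methoxy-2,2-dimethyl-2H-chromen-6-yl)-4H-chromen-4-one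
Conditions: K2CO3, MeOH, 0 °C → rt, argon; NH4Cl (aq.) work-up
Reagents that add atoms: none
Why: Base-mediated transesterification of the two aryl acetates to methyl acetate, mild and brief enough to leave the chromene, the aryl methyl ether and the base-sensitive γ-pyrone untouched.

Compound list
1 | 4-methoxyresorcinol (4-methoxybenzene-1,3-diol) | COc1ccc(O)cc1O | starting material
2 | [(2,4-dihydroxy-5-methoxyphenyl)methylidene]dimethylammonium chloride | COc1cc(C=[N+](C)C)c(O)cc1O.[Cl-] | intermediate (not isolated)
3 | 2,4-dihydroxy-5-methoxybenzaldehyde | COc1cc(C=O)c(O)cc1O | intermediate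
4 | 3-methylbut-2-enal | CC(C)=CC=O | starting material
5 | 2-hydroxy-5-methoxy-3-(3-methylbut-2-en-1-ylidene)-4-oxocyclohexa-1,5-diene-1-carbaldehyde (ortho-quinone methide, geometry of the exocyclic alkene not fixed) | O=CC1=C(O)C(=CC=C(C)C)C(=O)C(OC)=C1 | intermediate (not isolated)
6 | 5-hydroxy-8-methoxy-2,2-dimethyl-2H-chromene-6-carbaldehyde | COc1cc(C=O)c(O)c2C=CC(C)(C)Oc12 | intermediate
7 | 5-hydroxy-8-methoxy-2,2-dimethylchroman-6-carbaldehyde | COc1cc(C=O)c(O)c2CCC(C)(C)Oc12 | intermediate
8 | 8-methoxy-5-(methoxymethoxy)-2,2-dimethylchroman-6-carbaldehyde | COCOc1c(C=O)cc(OC)c2OC(C)(C)CCc12 | intermediate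
9 | 2,4-dihydroxyacetophenone | CC(=O)c1ccc(O)cc1O | starting material
10 | 1-[2-hydroxy-4-(methoxymethoxy)phenyl]ethanone | CC(=O)c1ccc(OCOC)cc1O | intermediate
11 | (E)-1-[2-hydroxy-4-(methoxymethoxy)phenyl]-3-[8-methoxy-5-(methoxymethoxy)-2,2-dimethylchroman-6-yl]prop-2-en-1-one | COCOc1ccc(C(=O)/C=C/c2cc(OC)c3OC(C)(C)CCc3c2OCOC)c(O)c1 | intermediate
12 | 2-(dinitratothallio)-1-[2-hydroxy-4-(methoxymethoxy)phenyl]-3-methoxy-3-[8-methoxy-5-(methoxymethoxy)-2,2-dimethylchroman-6-yl]propan-1-one (oxythallation adduct, racemic, relative configuration not defined) | COCOc1ccc(C(=O)C([Tl](O[N+](=O)[O-])O[N+](=O)[O-])C(OC)c2cc(OC)c3OC(C)(C)CCc3c2OCOC)c(O)c1 | intermediate (not isolated)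
13 | 1-[2-hydroxy-4-(methoxymethoxy)phenyl]-3,3-dimethoxy-2-[8-methoxy-5-(methoxymethoxy)-2,2-dimethylchroman-6-yl]propan-1-one (racemic) | COCOc1ccc(C(=O)C(C(OC)OC)c2cc(OC)c3OC(C)(C)CCc3c2OCOC)c(O)c1 | intermediate
14 | 7-hydroxy-3-(5-hydroxy-8-methoxy-2,2-dimethylchroman-6-yl)-4H-chromen-4-one | COc1cc(-c2coc3cc(O)ccc3c2=O)c(O)c2c1OC(C)(C)CC2 | intermediate
15 | 3-(5-acetoxy-8-methoxy-2,2-dimethylchroman-6-yl)-4-oxo-4H-chromen-7-yl acetate | COc1cc(-c2coc3cc(OC(C)=O)ccc3c2=O)c(OC(C)=O)c2c1OC(C)(C)CC2 | intermediate
16 | 3-(5-acetoxy-8-methoxy-2,2-dimethyl-2H-chromen-6-yl)-4-oxo-4H-chromen-7-yl acetate | COc1cc(-c2coc3cc(OC(C)=O)ccc3c2=O)c(OC(C)=O)c2c1OC(C)(C)C=C2 | intermediate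
17 | 7-hydroxy-3-(5-hydroxy-8-methoxy-2,2-dimethyl-2H-chromen-6-yl)-4H-chromen-4-one | COc1cc(-c2coc3cc(O)ccc3c2=O)c(O)c2c1OC(C)(C)C=C2 | target

Total step count: 11. Longest linear sequence: 10 steps (steps 1–4 and 6–11, from 4-methoxyresorcinol); step 5 is the one-step side branch.

Steps most likely to fail

Step 7. The ring A phenol may close onto the thallated enone (aurone or flavone formation) instead of letting ring B migrate. The nitric acid released may also strip the ring B MOM group, after which the thallium salt would oxidise the freed para-methoxyphenol. Thallium salts are also highly toxic, and the TlNO3 precipitate has to be filtered off and segregated. The fallback sets out from chalcone 11 and closes ring C before the aryl shift. NaOAc in refluxing EtOH (intramolecular oxa-Michael addition of the ring A phenol) should give the racemic flavanone 7-(methoxymethoxy)-2-[8-methoxy-5-(methoxymethoxy)-2,2-dimethylchroman-6-yl]chroman-4-one F1. PhI(OH)OTs in MeCN at 60–80 °C should then bring about the known hypervalent iodine 2,3-aryl shift of flavanones: the enol is attacked at C3 by the iodine reagent, the electron-rich ring B moves from C2 to C3 as iodobenzene leaves, and a proton is lost. This gives 7-(methoxymethoxy)-3-[8-methoxy-5-(methoxymethoxy)-2,2-dimethylchroman-6-yl]-4H-chromen-4-one F2. No free phenol and no acetal closure are involved. HCl in MeOH, as in step 8, removes both MOM groups and the sequence rejoins the route at 14.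

Step 10. Hydride abstraction from C4 may be slow because the acetates make the chroman ring electron-poor, and forcing the reaction may over-oxidise ring B. The fallback sets out from diacetate 15 and replaces hydride abstraction by a radical pathway. NBS with AIBN (cat.) in refluxing PhCF3 should brominate the benzylic C4 position to give racemic 3-(5-acetoxy-4-bromo-8-methoxy-2,2-dimethylchroman-6-yl)-4-oxo-4H-chromen-7-yl acetate F3. DBU in toluene then eliminates HBr (E2) to give the chromene and the sequence rejoins the route at 16.

Step 2. C-alkylation at the crowded carbon between the two phenolic oxygens may be incomplete, and the enal may self-condense under the basic conditions. The fallback sets out from aldehyde 3 and attaches the five-carbon unit to oxygen first. 3-Chloro-3-methylbut-1-yne with DBU and CuCl2 (cat.) in MeCN at 0 °C should alkylate the free 4-hydroxyl to give 2-hydroxy-5-methoxy-4-[(2-methylbut-3-yn-2-yl)oxy]benzaldehyde F4. Heating F4 in N,N-diethylaniline at about 200 °C triggers an aromatic Claisen rearrangement to C3, the only free ortho position, giving 2,4-dihydroxy-5-methoxy-3-(3-methylbuta-1,2-dien-1-yl)benzaldehyde F5 (not isolated). A 1,5-hydrogen shift converts F5 into quinone methide 5, which closes, and the sequence rejoins the route at 6.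

Further compounds
F1 | step 7 | 7-(methoxymethoxy)-2-[8-methoxy-5-(methoxymethoxy)-2,2-dimethylchroman-6-yl]chroman-4-one (racemic) | COCOc1ccc2C(=O)CC(Oc2c1)c1cc(OC)c2OC(C)(C)CCc2c1OCOC
F2 | step 7 | 7-(methoxymethoxy)-3-[8-methoxy-5-(methoxymethoxy)-2,2-dimethylchroman-6-yl]-4H-chromen-4-one | COCOc1ccc2c(c1)occ(-c1cc(OC)c3OC(C)(C)CCc3c1OCOC)c2=O
F3 | step 10 | 3-(5-acetoxy-4-bromo-8-methoxy-2,2-dimethylchroman-6-yl)-4-oxo-4H-chromen-7-yl acetate (racemic) | COc1cc(-c2coc3cc(OC(C)=O)ccc3c2=O)c(OC(C)=O)c2c1OC(C)(C)CC2Br
F4 | step 2 | 2-hydroxy-5-methoxy-4-[(2-methylbut-3-yn-2-yl)oxy]benzaldehyde | COc1cc(C=O)c(O)cc1OC(C)(C)C#C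
F5 | step 2 | 2,4-dihydroxy-5-methoxy-3-(3-methylbuta-1,2-dien-1-yl)benzaldehyde | COc1cc(C=O)c(O)c(C=C=C(C)C)c1O
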